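**Plan**
Cuts, in retrosynthetic order: the three O–CH3 bonds; then bonds C2–C3 and C4–C5 of the cyclohexa-2,5-dien-1-one ring (C1 = C=O, C4 = carbon of the exocyclic C=C), which splits the ring into a C≡CH unit and a four-carbon diene.
Enabling feature: in the 4-(diarylmethylidene)cyclohexa-2,5-dienone, the exocyclic carbon, C4 and C3 are the C(OH)–C≡CH of a doubly benzylic tertiary propargylic alcohol, and C2–C1(=O)–C6–C5 are a 1-methoxy-3-silyloxybutadiene; alcohol + diene − MeOH − Me3SiOH is exactly the quinone methide oxidation level, with C=O para to the exocyclic carbon as the diene polarity demands.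
Further cuts: C(OH)–C≡CH (acetylide to ketone), ring A–C≡C (Sonogashira), C(=O)–anisyl (Grignard on acid chloride), ring A–anisyl (carboxylate-directed C–H arylation); ring A is bought as 2-bromo-3-methylbenzoic acid.
Forward order: ring A and the three anisyl rings are joined first (steps 1–4), the dienone ring is built last from open-chain carbons (step 5), and demethylation ends the route (step 6).
Stereochemistry: the target has no stereocentre and no stereogenic double bond (the exocyclic alkene carries a symmetric ring); the racemic carbinol centre of 10 is erased in step 5.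

Key step: step 5

Assumption: the dienone ring and the 4-hydroxyphenyl ring on the central carbon exchange roles by proton tautomerism, so it does not matter which of the two is made from the diene.

**Step 1**
Reactants: 1 2-bromo-3-methylbenzoic acid; 2 4-iodoanisole
Product: 3 2-bromo-6-(4-methoxyphenyl)-3-methylbenzoic acid
Conditions: Pd(OAc)2 (5 mol %), AgOAc (1.3 equiv), 2 (3 equiv), AcOH, 120 °C
Reagents that add atoms: none
Why: Carboxylate-directed ortho C–H arylation with an aryl iodide (cycle between divalent and tetravalent palladium, AgOAc as iodide acceptor) should arylate C6, the only free position ortho to the carboxyl group, and should leave the C–Br bond alone because no zerovalent palladium is involved.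

**Step 2**
Reactants: 3 2-bromo-6-(4-methoxyphenyl)-3-methylbenzoic acid; 4 (4-methoxyphenyl)magnesium bromide
Product: 6 [2-bromo-6-(4-methoxyphenyl)-3-methylphenyl](4-methoxyphenyl)methanone, via acid chloride 5 (not isolated)
Conditions: (COCl)2, DMF (cat), CH2Cl2, 0 °C to rt, evaporation; then 4 (1.2 equiv), CuI (10 mol %), THF, −40 to 0 °C
Reagents that add atoms: none
Why: Copper-catalysed acylation of an aryl Grignard reagent by an acid chloride should stop at the ketone because the carbonyl group of 6 is flanked by two ortho substituents, and at −40 °C the aryl bromide should not undergo halogen–magnesium exchange.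

**Step 3**
Reactants: 6 [2-bromo-6-(4-methoxyphenyl)-3-methylphenyl](4-methoxyphenyl)methanone; 7 4-ethynylanisole
Product: 8 (4-methoxyphenyl){6-(4-methoxyphenyl)-2-[(4-methoxyphenyl)ethynyl]-3-methylphenyl}methanone
Conditions: PdCl2(MeCN)2 (2 mol %), XPhos (6 mol %), Cs2CO3, MeCN, 80 °C
Reagents that add atoms: none
Why: Copper-free Sonogashira coupling should succeed because the ortho acyl group activates the C–Br bond for oxidative addition and the bulky biarylphosphine copes with the two ortho substituents.

**Step 4**
Reactants: 8 (4-methoxyphenyl){6-(4-methoxyphenyl)-2-[(4-methoxyphenyl)ethynyl]-3-methylphenyl}methanone; 9 ethynylmagnesium bromide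
Product: 10 1-(4-methoxyphenyl)-1-{6-(4-methoxyphenyl)-2-[(4-methoxyphenyl)ethynyl]-3-methylphenyl}prop-2-yn-1-ol (racemic)
Conditions: 9 (3 equiv), LaCl3·2LiCl (0.3 equiv), THF, 0 °C to rt; aqueous NH4Cl
Reagents that add atoms: none
Why: 1,2-Addition of a small acetylide to the non-enolisable diaryl ketone, assisted by the oxophilic lanthanum salt, should give the tertiary propargylic alcohol, whose new stereocentre is formed racemic and needs no control because step 5 destroys it.

**Step 5**
Reactants: 10 1-(4-methoxyphenyl)-1-{6-(4-methoxyphenyl)-2-[(4-methoxyphenyl)ethynyl]-3-methylphenyl}prop-2-yn-1-ol; 11 trans-1-methoxy-3-(trimethylsilyloxy)buta-1,3-diene (the Danishefsky diene)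
Product: 14 4-[(4-methoxyphenyl){6-(4-methoxyphenyl)-2-[(4-methoxyphenyl)ethynyl]-3-methylphenyl}methylidene]cyclohexa-2,5-dien-1-one, via allenyl enone 12 (not isolated), via methoxycyclohexenone 13 (not isolated)
Conditions: 11 (3 equiv), TMSOTf (0.2 equiv), 4 Å MS, CH2Cl2, −78 to 0 °C; then TFA (0.1 equiv), 0 °C
Reagents that add atoms: none
Why: Proposed new method: TMSOTf should ionise the doubly benzylic tertiary propargylic alcohol 10 (after O-silylation in the flask by the first equivalent of 11) to a diaryl propargyl/allenyl cation, which the nucleophilic CH2 terminus of 11 attacks at the unhindered alkyne CH (first bond) to give allene 12 after silyl transfer. The silyl-activated β-methoxy enone of 12 is then attacked at its CH(OMe) carbon by the central allene carbon (second bond), the resulting diarylmethyl cation loses the ring proton next to the carbonyl group to give 13, and acid-induced β-elimination of methanol leaves the cross-conjugated dienone 14. The closest known reaction types are the Lewis-acid-catalysed propargylic substitution of tertiary propargylic alcohols by silyl enol ethers with attack at the alkyne terminus (allene formation) and the stepwise Mukaiyama–Michael/elimination benzannulation of 1-methoxy-3-silyloxydienes with acetylenic ketones; new is their merger on a propargylic cation, so that the ring arrives at the quinone methide oxidation level. The one ring closed is the six-membered carbocycle, by a 6-endo-trig cation–olefin (Prins-type) attack of the allene on the enone β-carbon (a 6π electrocyclisation of the dienol form of 12 would close the same ring). No stereocentre survives, since the allene axis and the methoxy-bearing carbon are transient and the new ring is symmetric about the exocyclic double bond. The step needs attack at the alkyne terminus instead of the carbinol carbon (secured by the alkynyl and aryl groups ortho to it on ring A), the para placement of C=O and the exocyclic carbon (secured by the polarity of 11, CH2 nucleophilic and CH(OMe) electrophilic), and no diversion by the diarylalkyne, by Friedel–Crafts closure onto the neighbouring anisyl ring or by thermal cyclisation of the enyne–allene unit of 12 (the alkyne cannot ionise, the arene position concerned is meta to OMe, and the cationic closure runs below 0 °C).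

**Step 6**
Reactants: 14 4-[(4-methoxyphenyl){6-(4-methoxyphenyl)-2-[(4-methoxyphenyl)ethynyl]-3-methylphenyl}methylidene]cyclohexa-2,5-dien-1-one
Product: 15 Selaginellin U, 4-[(4-hydroxyphenyl){6-(4-hydroxyphenyl)-2-[(4-hydroxyphenyl)ethynyl]-3-methylphenyl}methylidene]cyclohexa-2,5-dien-1-one
Conditions: BBr3 (8 equiv), CH2Cl2, −78 °C to rt; then H2O, NaHCO3
Reagents that add atoms: none
Why: Cleavage of aryl methyl ethers by BBr3 should free the three phenols while the boron-bound dienone is held as a stabilised triarylmethyl cation that returns the quinone methide on hydrolysis, the diarylalkyne being inert to BBr3 at or below room temperature.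

**Compound list**
1 | 2-bromo-3-methylbenzoic acid | Cc1cccc(C(=O)O)c1Br | starting material
2 | 4-iodoanisole (1-iodo-4-methoxybenzene) | COc1ccc(I)cc1 | starting material
3 | 2-bromo-6-(4-methoxyphenyl)-3-methylbenzoic acid | Cc1ccc(-c2ccc(OC)cc2)c(C(=O)O)c1Br | intermediate
4 | (4-methoxyphenyl)magnesium bromide, THF solution | COc1ccc([Mg]Br)cc1 | starting material
5 | 2-bromo-6-(4-methoxyphenyl)-3-methylbenzoyl chloride, formed in the flask | Cc1ccc(-c2ccc(OC)cc2)c(C(=O)Cl)c1Br | intermediate
6 | [2-bromo-6-(4-methoxyphenyl)-3-methylphenyl](4-methoxyphenyl)methanone | Cc1ccc(-c2ccc(OC)cc2)c(C(=O)c2ccc(OC)cc2)c1Br | intermediate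
7 | 4-ethynylanisole (1-ethynyl-4-methoxybenzene) | C#Cc1ccc(OC)cc1 | starting material
8 | (4-methoxyphenyl){6-(4-methoxyphenyl)-2-[(4-methoxyphenyl)ethynyl]-3-methylphenyl}methanone | Cc1ccc(-c2ccc(OC)cc2)c(C(=O)c2ccc(OC)cc2)c1C#Cc1ccc(OC)cc1 | intermediate
9 | ethynylmagnesium bromide, THF solution | C#C[Mg]Br | starting material
10 | 1-(4-methoxyphenyl)-1-{6-(4-methoxyphenyl)-2-[(4-methoxyphenyl)ethynyl]-3-methylphenyl}prop-2-yn-1-ol, racemic | Cc1ccc(-c2ccc(OC)cc2)c(C(O)(C#C)c2ccc(OC)cc2)c1C#Cc1ccc(OC)cc1 | intermediate
11 | trans-1-methoxy-3-(trimethylsilyloxy)buta-1,3-diene | CO/C=C/C(=C)O[Si](C)(C)C | starting material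
12 | (1E)-1-methoxy-7-(4-methoxyphenyl)-7-{6-(4-methoxyphenyl)-2-[(4-methoxyphenyl)ethynyl]-3-methylphenyl}hepta-1,5,6-trien-3-one, racemic allene, formed in the flask | Cc1ccc(-c2ccc(OC)cc2)c(C(=C=CCC(=O)/C=C/OC)c2ccc(OC)cc2)c1C#Cc1ccc(OC)cc1 | intermediate
13 | 5-methoxy-4-[(4-methoxyphenyl){6-(4-methoxyphenyl)-2-[(4-methoxyphenyl)ethynyl]-3-methylphenyl}methylidene]cyclohex-2-en-1-one, mixture of isomers that converge, formed in the flask | Cc1ccc(-c2ccc(OC)cc2)c(C(=C2C=CC(=O)CC2OC)c2ccc(OC)cc2)c1C#Cc1ccc(OC)cc1 | intermediate
14 | 4-[(4-methoxyphenyl){6-(4-methoxyphenyl)-2-[(4-methoxyphenyl)ethynyl]-3-methylphenyl}methylidene]cyclohexa-2,5-dien-1-one | Cc1ccc(-c2ccc(OC)cc2)c(C(=C2C=CC(=O)C=C2)c2ccc(OC)cc2)c1C#Cc1ccc(OC)cc1 | intermediate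
15 | Selaginellin U | Cc1ccc(-c2ccc(O)cc2)c(C(=C2C=CC(=O)C=C2)c2ccc(O)cc2)c1C#Cc1ccc(O)cc1 | target

**Count**
Total steps: 6. Longest linear sequence: 6 steps (1 to 15).

**Steps most likely to fail**

Step 5 (Proposed new method). The cation may be attacked at the carbinol carbon instead of the alkyne terminus. The diene may be lost by protonolysis before the cation forms. The sequence may also stall at open-chain adduct 12, whose enyne–allene unit could then cyclise thermally, or the cation may close onto the neighbouring anisyl ring. The fallback uses known chemistry and gives up the ring construction. It sets out from 8: addition of 4 (LaCl3·2LiCl, THF, 0 °C to rt) should give bis(4-methoxyphenyl){6-(4-methoxyphenyl)-2-[(4-methoxyphenyl)ethynyl]-3-methylphenyl}methanol F1. BBr3 in CH2Cl2 followed by aqueous work-up should cleave its four methyl ethers and dehydrate the carbinol through the triarylmethyl cation. The fallback comes back to the route at 15.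

Step 1. The ortho-disubstituted acid may lose CO2 under hot silver/acid conditions, the C–Br bond may be attacked, or C–H palladation may be slow next to the bromine-bearing ring position. The fallback replaces the catalytic C–H arylation by stoichiometric directed metalation and a cross-coupling. It sets out from 1: carboxylate-directed ortho-lithiation (LiTMP, 2.2 equiv, THF, −78 °C; C6 is the only position ortho to the carboxylate) and iodine quench should give 2-bromo-6-iodo-3-methylbenzoic acid F2. Suzuki–Miyaura coupling with 4-methoxyphenylboronic acid [Pd(PPh3)4, K2CO3, dioxane/H2O, 70 °C], selective for the C–I bond, should then give the biaryl acid. The fallback comes back to the route at 3.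

Step 6. The boron-bound triarylmethyl cation may undergo Friedel–Crafts closure to a fluorene or bromide addition, and the ether on the cation-bearing ring may be cleaved incompletely. The fallback moves the demethylation to a stage without alkyne or ionisable carbon and ends with fluoride. It sets out from 6:
- BBr3 (CH2Cl2) should give [2-bromo-6-(4-hydroxyphenyl)-3-methylphenyl](4-hydroxyphenyl)methanone F3.
- TBSCl and imidazole (DMF) should give its bis(tert-butyldimethylsilyl) ether F4.
- Sonogashira coupling with commercial tert-butyl(4-ethynylphenoxy)dimethylsilane [PdCl2(PPh3)2, CuI, Et3N, 70 °C] should give the tris(silyl ether) alkynyl ketone F5 (8 with OTBS in place of each OMe).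
- Addition of 9 as in step 4 should give the propargylic alcohol F6 (10 with OTBS in place of each OMe).
- Annulation with 11 as in step 5 should give the quinone methide tris(silyl ether) F7 (14 with OTBS in place of each OMe).
- TBAF buffered with AcOH (THF, 0 °C) should remove the three silyl groups.

The fallback comes back to the route at 15.

**Further compounds**
F1 | step 5 | bis(4-methoxyphenyl){6-(4-methoxyphenyl)-2-[(4-methoxyphenyl)ethynyl]-3-methylphenyl}methanol | Cc1ccc(-c2ccc(OC)cc2)c(C(O)(c2ccc(OC)cc2)c2ccc(OC)cc2)c1C#Cc1ccc(OC)cc1
F2 | step 1 | 2-bromo-6-iodo-3-methylbenzoic acid | Cc1ccc(I)c(C(=O)O)c1Br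
F3 | step 6 | [2-bromo-6-(4-hydroxyphenyl)-3-methylphenyl](4-hydroxyphenyl)methanone | Cc1ccc(-c2ccc(O)cc2)c(C(=O)c2ccc(O)cc2)c1Br
F4 | step 6 | [2-bromo-6-(4-{[tert-butyl(dimethyl)silyl]oxy}phenyl)-3-methylphenyl](4-{[tert-butyl(dimethyl)silyl]oxy}phenyl)methanone | Cc1ccc(-c2ccc(O[Si](C)(C)C(C)(C)C)cc2)c(C(=O)c2ccc(O[Si](C)(C)C(C)(C)C)cc2)c1Br
F5 | step 6 | tris(tert-butyldimethylsilyl ether) analogue of ketone 8 | Cc1ccc(-c2ccc(O[Si](C)(C)C(C)(C)C)cc2)c(C(=O)c2ccc(O[Si](C)(C)C(C)(C)C)cc2)c1C#Cc1ccc(O[Si](C)(C)C(C)(C)C)cc1
F6 | step 6 | tris(tert-butyldimethylsilyl ether) analogue of propargylic alcohol 10, racemic | Cc1ccc(-c2ccc(O[Si](C)(C)C(C)(C)C)cc2)c(C(O)(C#C)c2ccc(O[Si](C)(C)C(C)(C)C)cc2)c1C#Cc1ccc(O[Si](C)(C)C(C)(C)C)cc1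
F7 | step 6 | tris(tert-butyldimethylsilyl ether) analogue of quinone methide 14 | Cc1ccc(-c2ccc(O[Si](C)(C)C(C)(C)C)cc2)c(C(=C2C=CC(=O)C=C2)c2ccc(O[Si](C)(C)C(C)(C)C)cc2)c1C#Cc1ccc(O[Si](C)(C)C(C)(C)C)cc1
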